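**Plan** (locants C1–C15 are those of the target's germacranolide skeleton)

1. Retrosynthesis: C2–C3 and O–C10 are cut together, last; then C4=C5 (RCM), the O11–C3 ester together with C13–Cl (acid chloride opening of an 11,13-epoxide), the O8 angelate, the C9–C10 epoxide, C9=C10 (Wittig) and the C5/C9 ends (cleavage of a cyclopentene).
2. Forward: bicyclic lactone 1 → C11 methylene → exo 11,13-epoxide → lactone moved from O8 to C6 → cyclopentene cleaved to a C6 vinyl group and the C8 side chain → E-enone → epoxide → O8 angelate → C13 chloride/O11 methacrylate → RCM to the seven-membered lactone ring B → one-flask ring expansion and furanone closure.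
3. Enabling feature: the tertiary O11 lies cis to C5 and C8 on the γ-lactone (ring A). An O11–C3 lactone (ring B: C3, C4, C5, C6, C7, C11, O11) therefore holds the C3 carbonyl beside the C8 side chain. The C2 enolate takes C3 from O11, which turns ring B into the ten-membered carbocycle; the C3 enol oxygen then opens the C9–C10 epoxide at C10 and closes the furanone, freeing the C11 and C9 hydroxyls.
4. Stereochemistry: C7/C8 come from 1; C11 from exo epoxidation (brought cis to C8 by the lactone shift); C6 from cis iodolactonisation; C9/C10 from hydroxyl-directed epoxidation, with C10 inverted in the last step; C4=C5 is Z by ring B, C9=C10 E and the angelate Z come from the reagents.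

Key step: step 12

Remark on the chemistry: the (1R,5S) enantiomer of 2-oxabicyclo[3.3.0]oct-6-en-3-one is taken as a catalogue compound; in 1 the lactone oxygen is O8, the ring-fusion carbons are C8 and C7, the alkene is C5=C6 and the lactone CH2 is C11.

**Route**

Step 1
Reactants: 1 (1R,5S)-2-oxabicyclo[3.3.0]oct-6-en-3-one
Product: 5 α-methylene lactone (C11=C13H2), via lithium enolate 2 (not isolated), via Mannich base 3 (not isolated), via ammonium iodide 4 (not isolated)
Conditions: LiN(i-Pr)2, THF, −78 °C; CH2=NMe2+ I−, −78 °C → rt; MeI, MeOH, rt; DBU, CH2Cl2, rt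
Reagents that add atoms: Eschenmoser's salt (N,N-dimethylmethyleneiminium iodide), C=[N+](C)C.[I-]
Why: Mannich reaction of the lactone enolate, quaternisation and E2 loss of trimethylamine is the standard α-methylenation of γ-lactones; C11 becomes sp2 and the ring-fusion centres C7 and C8 are not touched.

Step 2
Reactants: 5 α-methylene lactone
Product: 6 exo spiro-epoxide (11,13-epoxide)
Conditions: t-BuOOH (decane), DBU, CH2Cl2, 0 °C
Reagents that add atoms: tert-butyl hydroperoxide, CC(C)(C)OO
Why: Weitz–Scheffer nucleophilic epoxidation: the peroxide anion adds to C13 and the lactone enolate closes on oxygen from the convex face of the cis-bicyclo[3.3.0] skeleton, so the epoxide oxygen should be exo (cis to H7), which fixes C11; the isolated cyclopentene is inert to the nucleophilic oxidant.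

Step 3
Reactants: 6 exo spiro-epoxide
Product: 8 iodolactone, via lithium carboxylate 7 (not isolated)
Conditions: LiOH, THF/H2O, 0 °C; then NaHCO3, KI, I2, H2O/THF, 0 °C → rt, dark
Reagents that add atoms: lithium hydroxide, [Li+].[OH-]; iodine, II
Why: Saponification followed by iodolactonisation (5-exo, anti addition) moves the lactone from O8 to C6: the carboxylate attacks C6 from the face that carries its side chain, giving the cis-fused lactone (C6 set, iodide trans at C5, C8–OH free), and the shift places the C11 epoxide oxygen cis to C8 as the target needs.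

Step 4
Reactants: 8 iodolactone
Product: 9 cyclopentenol lactone (C5=C9)
Conditions: DBU, THF, 60 °C
Reagents that add atoms: none
Why: Anti E2 elimination: the only hydrogen anti to the C5 iodide is on C9 (H6 is syn), so the alkene should form at C5=C9 and leave O6, C11 and O8 all cis on the cyclopentene.

Step 5
Reactants: 9 cyclopentenol lactone
Product: 11 lactol alcohol, via lactol aldehyde 10 (not isolated)
Conditions: O3, CH2Cl2/MeOH, −78 °C; Me2S, −78 → 0 °C; NaBH4, MeOH, −78 °C
Reagents that add atoms: ozone, [O-][O+]=O
Why: Ozonolysis cleaves C5=C9 to two aldehydes; C5 is trapped at once by the cis C8 hydroxyl as a five-membered lactol, so only the free C9 aldehyde should be reduced by borohydride at low temperature (aldehyde reduction in the presence of a hemiacetal).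

Step 6
Reactants: 11 lactol alcohol
Product: 12 vinyl diol
Conditions: Ph3PCH3Br, KN(SiMe3)2, THF, 0 °C; then 11, −78 → 0 °C
Reagents that add atoms: methyltriphenylphosphonium bromide, C[P+](c1ccccc1)(c1ccccc1)c1ccccc1.[Br-]
Why: Wittig methylenation of the open hydroxy-aldehyde form of the lactol, as used for sugar lactols, turns C5 into the C6 vinyl group and frees the C8 hydroxyl; the lactone has no α-hydrogen and the low temperature should keep the alkoxides from attacking it.

Step 7
Reactants: 12 vinyl diol
Product: 14 γ-hydroxy E-enone, via hydroxy aldehyde 13 (not isolated)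
Conditions: TEMPO (cat.), PhI(OAc)2, CH2Cl2, rt; then Ph3P=C(CH3)C(O)CH3, 40 °C
Reagents that add atoms: 3-(triphenylphosphoranylidene)butan-2-one, CC(=O)C(C)=P(c1ccccc1)(c1ccccc1)c1ccccc1
Why: The TEMPO/PhI(OAc)2 couple oxidises the primary C9 alcohol and leaves the secondary C8 alcohol, and the stabilised ylide added to the same flask should give the trisubstituted E-enone (Wittig reaction).

Step 8
Reactants: 14 γ-hydroxy E-enone
Product: 15 bis-epoxide hydroxy ketone
Conditions: t-BuOOH, n-BuLi, THF, −78 → −20 °C
Reagents that add atoms: tert-butyl hydroperoxide, CC(C)(C)OO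
Why: Hydroxyl-directed Weitz–Scheffer epoxidation: allylic 1,3-strain with the C10 methyl group holds H8 in the alkene plane and the lithium-bound C8 oxygen delivers the peroxide to its own face, which should give the threo (syn) trans-epoxide and so set C9 and C10 relative to C8.

Step 9
Reactants: 15 bis-epoxide hydroxy ketone
Product: 16 O8 angelate
Conditions: angelic acid, 2,4,6-Cl3C6H2COCl, Et3N, toluene, rt; then 15, DMAP, 60 °C
Reagents that add atoms: angelic acid [(Z)-2-methylbut-2-enoic acid], C/C=C(/C)C(=O)O
Why: Yamaguchi esterification of the only free hydroxyl through the preformed mixed anhydride is the usual way to make angelates without Z-to-E isomerisation; C8 keeps its configuration.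

Step 10
Reactants: 16 O8 angelate
Product: 17 chlorohydrin methacrylate
Conditions: CH2=C(CH3)COCl, n-Bu4NCl (cat.), BHT, 1,2-dichloroethane, 50 °C
Reagents that add atoms: methacryloyl chloride, C=C(C)C(Cl)=O
Why: Acylative opening of an epoxide by an acid chloride under chloride catalysis: chloride attacks the unhindered C13 methylene of the glycidic epoxide and the tertiary C11 alkoxide is acylated, so C11 keeps its configuration; the hindered trisubstituted C9–C10 epoxide should react more slowly.

Step 11
Reactants: 17 chlorohydrin methacrylate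
Product: 18 bridged bis-lactone
Conditions: second-generation Hoveyda–Grubbs catalyst (10 mol %), toluene (0.002 M), 80 °C
Reagents that add atoms: none
Why: Ring-closing metathesis between the C6 vinyl group and the O11 methacrylate, which are cis-1,3 on ring A, should close the seven-membered unsaturated lactone ring B with loss of ethylene; C4=C5 is Z by ring constraint and the angelate alkene is too hindered to take part.

Step 12
Reactants: 18 bridged bis-lactone
Product: 21 target CNP0272644.1, via lithium enolate 19 (not isolated), via ten-membered diketone 20 (not isolated)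
Conditions: LiN(SiMe3)2 (1.05 equiv), THF (0.005 M), −78 → −20 °C; AcOH (1.05 equiv); Et3N, LiClO4, 0 °C → rt
Reagents that add atoms: none
Why: Proposed new method: kinetic deprotonation at the only enolisable ketone position (the C2 methyl; C10 has no hydrogen) gives enolate 19, whose carbon adds to the C3 lactone carbonyl and expels the tertiary C11 alkoxide (a good leaving group, α to the C12 carbonyl), so ring B is exchanged for the ten-membered carbocycle as β-diketone 20; after buffering, the C3 enol(ate) oxygen opens the C9–C10 epoxide at C10 and closes the furanone. The closest known reaction types are the Baker–Venkataraman O-to-C acyl transfer (an intramolecular Claisen condensation) and the O-cyclisation of β-diketones that carry a leaving group at the γ-carbon to 3(2H)-furanones, here with an epoxide as leaving group and both events in one flask. The first closure is a 9-(enolendo)-exo-trig addition whose collapse expands ring B into the carbocycle; the second is a 5-exo-tet epoxide opening, the 6-endo attack at C9 being disfavoured and C-alkylation impossible (three-membered ring). C10 is set by inversion of the epoxide carbon fixed in step 8, C9 keeps its oxygen, and the Z C4=C5 bond and all other centres are untouched. The step needs acylation at C3 and not at the angelate or C12: the angelate would require a seven-membered transition state that contains the trans-epoxide, C12 is neopentylic, and C3 is held over the side chain by the cis O11/C5 bridge. It also needs the absence of a free alkoxide, which would shift the angelate to O9 or close the chlorohydrin; the AcOH/Et3N buffer should secure this by protonating the C9 alkoxide as it forms.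

**Compound list**

1 | (1R,5S)-2-oxabicyclo[3.3.0]oct-6-en-3-one (cis-fused; lactone on O8) | O=C1C[C@H]2C=CC[C@H]2O1 | starting material
2 | lithium enolate of 1 (C11=C12–OLi) | [Li+].[O-]C1=C[C@H]2C=CC[C@H]2O1 | intermediate
3 | Mannich base: 1 with an exo CH2NMe2 group at C11 | O=C1[C@H](CN(C)C)[C@H]2C=CC[C@H]2O1 | intermediate
4 | trimethylammonium iodide of 3 | [I-].O=C1[C@H](C[N+](C)(C)C)[C@H]2C=CC[C@H]2O1 | intermediate
5 | α-methylene lactone: 4-methylidene derivative of 1, ring fusion as in 1 | O=C1C(=C)[C@H]2C=CC[C@H]2O1 | intermediate
6 | exo spiro-epoxide: 11,13-epoxide of 5, epoxide O cis to H7 | O=C1[C@@]3(CO3)[C@H]2C=CC[C@H]2O1 | intermediate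
7 | lithium carboxylate from lactone opening of 6 (C8–OH free, cis to the side chain) | [Li+].[O-]C(=O)[C@@]3(CO3)[C@H]2C=CC[C@H]2O | intermediate
8 | iodolactone: O6–C12 lactone cis-fused at C6–C7, C5 iodide trans to O6, C8–OH cis to the lactone, 11,13-epoxide with O cis to C8 | O[C@@H]1C[C@@H](I)[C@@H]2OC(=O)[C@@]3(CO3)[C@H]12 | intermediate
9 | cyclopentenol lactone: as 8 with C5=C9 in place of the iodide (O6, C11, O8 all cis) | O[C@@H]1C=C[C@@H]2OC(=O)[C@@]3(CO3)[C@H]12 | intermediate
10 | lactol aldehyde: C5 hemiacetal closed on O8 (anomeric mixture), C9 aldehyde on C8, lactone and epoxide as in 9 | O=C[C@H]1OC(O)[C@@H]2OC(=O)[C@@]3(CO3)[C@H]12 | intermediate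
11 | lactol alcohol: as 10 with C9H2OH (anomeric mixture) | OC[C@H]1OC(O)[C@@H]2OC(=O)[C@@]3(CO3)[C@H]12 | intermediate
12 | vinyl diol: γ-lactone with C6 vinyl, C7 chain CH(OH)CH2OH (C8, C9) cis to the vinyl group, 11,13-epoxide | OC[C@@H](O)[C@@H]1[C@H](C=C)OC(=O)[C@@]12CO2 | intermediate
13 | hydroxy aldehyde: as 12 with C9 as CHO | O=C[C@@H](O)[C@@H]1[C@H](C=C)OC(=O)[C@@]12CO2 | intermediate
14 | γ-hydroxy E-enone: C8(OH)–C9H=C10(CH3)–C1(=O)–C2H3 | CC(=O)/C(C)=C/[C@@H](O)[C@@H]1[C@H](C=C)OC(=O)[C@@]12CO2 | intermediate
15 | bis-epoxide hydroxy ketone: trans C9–C10 epoxide syn (threo) to C8–OH | CC(=O)[C@@]1(C)O[C@@H]1[C@@H](O)[C@@H]2[C@H](C=C)OC(=O)[C@@]23CO3 | intermediate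
16 | O8 angelate of 15 | CC(=O)[C@@]1(C)O[C@@H]1[C@@H](OC(=O)/C(C)=C\C)[C@@H]2[C@H](C=C)OC(=O)[C@@]23CO3 | intermediate
17 | chlorohydrin methacrylate: C13H2Cl, O11 methacrylate, otherwise as 16 | CC(=O)[C@@]1(C)O[C@@H]1[C@@H](OC(=O)/C(C)=C\C)[C@@H]2[C@H](C=C)OC(=O)[C@@]2(OC(=O)C(C)=C)CCl | intermediate
18 | bridged bis-lactone: ring B = seven-membered lactone C3(=O)–O11 with Z C4=C5, bridging C6 and C11 of ring A | CC(=O)[C@@]1(C)O[C@@H]1[C@@H](OC(=O)/C(C)=C\C)[C@@H]2[C@@H]3/C=C(/C)C(=O)O[C@@]2(CCl)C(=O)O3 | intermediate
19 | lithium enolate of 18 (C1=C2) | [Li+].C=C([O-])[C@@]1(C)O[C@@H]1[C@@H](OC(=O)/C(C)=C\C)[C@@H]2[C@@H]3/C=C(/C)C(=O)O[C@@]2(CCl)C(=O)O3 | intermediate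
20 | ten-membered β-diketone (C1, C3) with C9–C10 epoxide, free C11–OH, formed as its lithium enolate | C/C=C(/C)C(=O)O[C@H]1[C@@H]2[C@H](/C=C(/C)C(=O)CC(=O)[C@@]3(C)O[C@H]13)OC(=O)[C@@]2(O)CCl | intermediate
21 | CNP0272644.1, (4Z,6S,7S,8S,9R,10R,11R)-furanoheliangolide: 8-O-angelate, 9-OH, 11-OH, 13-Cl | C/C=C(/C)C(=O)O[C@H]1[C@@H]2[C@H](/C=C(/C)C3=CC(=O)[C@](C)(O3)[C@@H]1O)OC(=O)[C@@]2(O)CCl | target

**Step count and risks**

Total step count: 12. Longest linear sequence: 12 steps (fully linear from 1).

Steps most likely to fail:

1. Step 12 (Proposed new method). The enolate may fail to reach C3 across the bridged lactone or may acylate elsewhere, or the epoxide may open too slowly so that a lingering alkoxide moves the angelate or closes the chlorohydrin. Fallback, from 17 back to 21, each stage a known reaction type and with the ten-membered ring closed last by metathesis: LiN(SiMe3)2 (THF, −78 °C) should move the methacryloyl group of 17 from O11 to C2 (Claisen-type O-to-C acyl transfer) to give the open-chain isopropenyl β-diketone F1. Et3N/LiClO4 should then close the furanone by O-alkylation at C10, with the epoxide as leaving group, to give the 5-isopropenyl-3(2H)-furanone F2. Ring-closing metathesis of the isopropenyl and C6 vinyl groups (second-generation Hoveyda–Grubbs catalyst, toluene, 80 °C, high dilution) should then form C4=C5 and give 21.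

2. Step 6. Under the basic ylide the C8 and C9 alkoxides may attack the lactone carbonyl (lactone migration) or the spiro-epoxide. Fallback, from 9 back to 13, avoiding lactol and ylide: ethenolysis of the cyclopentene (ethylene, second-generation Hoveyda–Grubbs catalyst, CH2Cl2) should give the divinyl hydroxy lactone F3. VO(acac)2/t-BuOOH should epoxidise only the vinyl group next to the free C8 hydroxyl and give the terminal epoxy alcohol F4 (C9 epimers, of no consequence). H5IO6 should cleave that terminal epoxide to hydroxy aldehyde 13, which enters the Wittig stage of step 7 and gives 14.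

3. Step 8. Facial selectivity may be poor, or the peroxide anion may attack the glycidic lactone. Fallback, from 14 back to 16, with the epoxide face set by a reagent-made carbinol: Yamaguchi angeloylation of 14 should give the angelate enone F5. Reduction with catecholborane and (S)-2-methyl-CBS-oxazaborolidine should give the (R)-configured C1 allylic alcohol F6. VO(acac)2/t-BuOOH epoxidation directed by the C1 hydroxyl (allylic 1,2-strain, erythro) should give the epoxy alcohol F7, and Dess–Martin oxidation of the C1 carbinol returns to the route at 16.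

**Further compounds**

F1 | step 12 | open-chain isopropenyl β-diketone (C3 acyl on C2, free C11–OH, C9–C10 epoxide) | C=C(C)C(=O)CC(=O)[C@@]1(C)O[C@@H]1[C@@H](OC(=O)/C(C)=C\C)[C@@H]2[C@H](C=C)OC(=O)[C@@]2(O)CCl
F2 | step 12 | 5-isopropenyl-3(2H)-furanone with C9–OH, O8 angelate and C6 vinyl | C=C(C)C1=CC(=O)[C@](C)(O1)[C@H](O)[C@@H](OC(=O)/C(C)=C\C)[C@@H]2[C@H](C=C)OC(=O)[C@@]2(O)CCl
F3 | step 6 | divinyl hydroxy lactone (C6 vinyl, C8 vinyl carbinol, 11,13-epoxide) | C=C[C@@H](O)[C@@H]1[C@H](C=C)OC(=O)[C@@]12CO2
F4 | step 6 | terminal epoxy alcohol from F3 (oxirane on the C8 carbinol, C9 epimers) | O[C@H](C1CO1)[C@@H]2[C@H](C=C)OC(=O)[C@@]23CO3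
F5 | step 8 | O8 angelate of enone 14 | CC(=O)/C(C)=C/[C@@H](OC(=O)/C(C)=C\C)[C@@H]1[C@H](C=C)OC(=O)[C@@]12CO2
F6 | step 8 | (R)-C1 allylic alcohol from F5 | C[C@@H](O)/C(C)=C/[C@@H](OC(=O)/C(C)=C\C)[C@@H]1[C@H](C=C)OC(=O)[C@@]12CO2
F7 | step 8 | C9–C10 epoxy alcohol from F6 (epoxide as in 16, C1 carbinol) | C[C@@H](O)[C@@]1(C)O[C@@H]1[C@@H](OC(=O)/C(C)=C\C)[C@@H]2[C@H](C=C)OC(=O)[C@@]23CO3
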